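**Plan**
- Retrosynthesis: the two phenols are unmasked last (O–CH3 on ring A, C–B on ring B). Ring B is then cut at two C–C bonds, C(OAr)–C(Br) and C(B)–C(H).
- Enabling feature: ring B carries three contiguous C–Br carbons followed by one C–H carbon. These four carbons are the diene of a tribromothiophene S,S-dioxide; the ether carbon and the hydroxyl carbon are the two carbons of an aryloxyalkynyl boronate.
- Forward: ring A comes intact from guaiacol by dibromination. Its phenol oxygen is carried through a vinyl ether and an ynol ether into the alkynyl boronate; the sulfone comes from tetrabromothiophene.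
- Ring B is the only ring formed, by [4+2] cycloaddition and loss of SO2, so the hindered diaryl ether C–O bond is never made by coupling. C–B oxidation and O-demethylation finish the route.
- Stereochemistry: the target has no stereocentre; the only selectivity needed is the orientation of the cycloaddition.

Key step: step 8

Remark: 4, 14 and 16 are racemic and 5 may form as a Z/E mixture; these stereo-elements vanish in the following transformation, so none needs control.

**Step 1**
Reactants: 1 guaiacol (2-methoxyphenol)
Product: 2 2,4-dibromo-6-methoxyphenol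
Conditions: NBS (2.05 equiv), MeCN, 0 °C → rt
Reagents that add atoms: N-bromosuccinimide, O=C1CCC(=O)N1Br
Why: Electrophilic aromatic bromination in which the free hydroxyl outranks the methoxy group as director and takes one bromine para and one ortho to itself, the positions para and ortho to the future ether oxygen of ring A.

**Step 2**
Reactants: 2 2,4-dibromo-6-methoxyphenol
Product: 3 1,5-dibromo-2-(ethenyloxy)-3-methoxybenzene
Conditions: vinyl acetate (3 equiv), [IrCl(cod)]2 (2 mol %, cod = 1,5-cyclooctadiene), Na2CO3 (0.6 equiv), PhMe, 100 °C
Reagents that add atoms: vinyl acetate, CC(=O)OC=C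
Why: Iridium-catalysed transfer vinylation of a phenol with vinyl acetate, driven by carbonate capture of the acetic acid, under which aryl bromides should remain untouched.

**Step 3**
Reactants: 3 1,5-dibromo-2-(ethenyloxy)-3-methoxybenzene
Product: 4 1,5-dibromo-2-(1,2-dibromoethoxy)-3-methoxybenzene (racemic)
Conditions: Br2 (1.0 equiv), CH2Cl2, −78 °C; concentrated cold and used crude
Reagents that add atoms: bromine, BrBr
Why: Electrophilic addition of bromine to the electron-rich enol ether C=C is far faster at −78 °C than substitution on the doubly brominated ring; the new stereocentre forms as a racemate and is destroyed in step 4.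

**Step 4**
Reactants: 4 1,5-dibromo-2-(1,2-dibromoethoxy)-3-methoxybenzene
Product: 6 1,5-dibromo-2-(ethynyloxy)-3-methoxybenzene, via bromovinyl ether 5 (not isolated)
Conditions: KOtBu (2.5 equiv), THF, −40 °C → rt; kept cold in solution and used at once
Reagents that add atoms: none
Why: Two consecutive base-induced dehydrobrominations (E2), the first to the bromovinyl ether and the second to the ynol ether, with a base that at or below room temperature should neither exchange nor eliminate the aryl bromides.

**Step 5**
Reactants: 6 1,5-dibromo-2-(ethynyloxy)-3-methoxybenzene; 7 2-isopropoxy-4,4,5,5-tetramethyl-1,3,2-dioxaborolane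
Product: 10 2-[(2,4-dibromo-6-methoxyphenoxy)ethynyl]-4,4,5,5-tetramethyl-1,3,2-dioxaborolane, via lithium acetylide 8 (not isolated), via lithium alkynylborate 9 (not isolated)
Conditions: LiN(SiMe3)2 (1.05 equiv), THF, −78 °C; 7 (1.1 equiv), −78 °C; HCl in Et2O (1.05 equiv), −78 °C → rt
Reagents that add atoms: none
Why: Standard preparation of a 1-alkynyl pinacol boronate by deprotonation of the terminal alkyne, trapping with the borate ester and release from the ate complex with one equivalent of anhydrous HCl; the silylamide is strong enough for the sp C–H but too weak to metalate the ring C–H between the two bromines or to exchange an aryl bromide.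

**Step 6**
Reactants: 11 tetrabromothiophene
Product: 13 2,3,4-tribromothiophene, via thienyllithium 12 (not isolated)
Conditions: n-BuLi (1.0 equiv), Et2O, −78 °C; then H2O, −78 °C → rt
Reagents that add atoms: none
Why: Bromine–lithium exchange occurs selectively at an α-position because the α-thienyl anion is the most stabilised, and protonation at −78 °C before warming should prevent halogen migration.

**Step 7**
Reactants: 13 2,3,4-tribromothiophene
Product: 15 2,3,4-tribromothiophene 1,1-dioxide, via thiophene S-oxide 14 (not isolated)
Conditions: (CF3CO)2O, H2O2 (50% aq.), CH2Cl2, 0 °C → rt; cold NaHCO3 wash, solvent exchanged to PhMe below rt and used directly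
Reagents that add atoms: hydrogen peroxide, OO, converted in the flask by trifluoroacetic anhydride into trifluoroperacetic acid, O=C(OO)C(F)(F)F
Why: Peracid S-oxidation of an electron-poor halothiophene to its S,S-dioxide, which needs the strongest peracid; the second oxidation is faster than the first, and the three halogens should slow self-dimerisation enough for the cold solution to be carried straight into step 8.

**Step 8**
Reactants: 10 2-[(2,4-dibromo-6-methoxyphenoxy)ethynyl]-4,4,5,5-tetramethyl-1,3,2-dioxaborolane; 15 2,3,4-tribromothiophene 1,1-dioxide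
Product: 17 2-[3,4,5-tribromo-2-(2,4-dibromo-6-methoxyphenoxy)phenyl]-4,4,5,5-tetramethyl-1,3,2-dioxaborolane, via bicyclic sulfone 16 (not isolated)
Conditions: PhMe, 80 °C, 15 (1.5 equiv) added in portions as a fresh solution
Reagents that add atoms: none
Why: The electron-poor, non-aromatic diene C2=C3–C4=C5 of sulfone 15 and the electron-rich ynol ether triple bond of 10 should combine in an inverse-electron-demand Diels–Alder reaction to the 7-thiabicyclo[2.2.1]heptadiene dioxide 16, which loses SO2 by cheletropic extrusion and aromatises to ring B. The closest known reaction type is the cycloaddition of tetrahalothiophene S,S-dioxides with alkynes to give polyhalobenzenes, together with the cycloaddition–extrusion chemistry of alkynyl boronates with electron-poor dienes. Ring B, the only ring formed, is closed by an intermolecular [4+2] cycloaddition that makes the C(OAr)–C(Br) and C(B)–C(H) bonds, followed by extrusion of the one-atom sulfur bridge. No stereocentre remains, because the two bridgehead centres of racemic 16 become aromatic carbons. The step needs regioselectivity: the boron-bearing carbon is the nucleophilic β-carbon of the ynol ether and should bond first to the only unsubstituted, least hindered α-carbon of the sulfone, leaving the oxygen-bearing carbon to close on the brominated α-carbon and keeping the bulky boronate away from bromine. Adding 15 in portions keeps its concentration low so that cycloaddition outruns self-dimerisation.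

**Step 9**
Reactants: 17 2-[3,4,5-tribromo-2-(2,4-dibromo-6-methoxyphenoxy)phenyl]-4,4,5,5-tetramethyl-1,3,2-dioxaborolane
Product: 18 3,4,5-tribromo-2-(2,4-dibromo-6-methoxyphenoxy)phenol
Conditions: H2O2 (30% aq.), NaOH (1 M aq.), THF, 0 °C
Reagents that add atoms: hydrogen peroxide, OO
Why: Oxidation of an aryl boronate to a phenol, in which hydroperoxide adds to boron and the aryl group migrates from boron to oxygen so that the C–O bond forms exactly at the former C–B carbon; aryl bromides, the diaryl ether and the methyl ether are inert at 0 °C.

**Step 10**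
Reactants: 18 3,4,5-tribromo-2-(2,4-dibromo-6-methoxyphenoxy)phenol
Product: 19 3,4,5-tribromo-2-(2,4-dibromo-6-hydroxyphenoxy)phenol (target)
Conditions: BBr3 (3 equiv), CH2Cl2, −78 °C → rt; then H2O
Reagents that add atoms: none
Why: Lewis-acid cleavage of the aryl methyl ether with BBr3, in which bromide attacks the methyl group of the O–B complex, leaves the diaryl ether C–O bonds and all C–Br bonds intact, and aqueous work-up frees both phenols.

**Compound list**
1 | guaiacol (2-methoxyphenol) | COc1ccccc1O | starting material
2 | 2,4-dibromo-6-methoxyphenol | COc1cc(Br)cc(Br)c1O | intermediate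
3 | 1,5-dibromo-2-(ethenyloxy)-3-methoxybenzene | COc1cc(Br)cc(Br)c1OC=C | intermediate
4 | 1,5-dibromo-2-(1,2-dibromoethoxy)-3-methoxybenzene (racemic) | COc1cc(Br)cc(Br)c1OC(Br)CBr | intermediate
5 | 1,5-dibromo-2-{[(Z)-2-bromoethenyl]oxy}-3-methoxybenzene | COc1cc(Br)cc(Br)c1O/C=C\Br | intermediate
6 | 1,5-dibromo-2-(ethynyloxy)-3-methoxybenzene | COc1cc(Br)cc(Br)c1OC#C | intermediate
7 | 2-isopropoxy-4,4,5,5-tetramethyl-1,3,2-dioxaborolane | CC(C)OB1OC(C)(C)C(C)(C)O1 | starting material
8 | lithium (2,4-dibromo-6-methoxyphenoxy)acetylide | [Li]C#COc1c(OC)cc(Br)cc1Br | intermediate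
9 | lithium [(2,4-dibromo-6-methoxyphenoxy)ethynyl](isopropoxy)(pinacolato)borate | [Li+].CC(C)O[B-]1(C#COc2c(OC)cc(Br)cc2Br)OC(C)(C)C(C)(C)O1 | intermediate
10 | 2-[(2,4-dibromo-6-methoxyphenoxy)ethynyl]-4,4,5,5-tetramethyl-1,3,2-dioxaborolane | COc1cc(Br)cc(Br)c1OC#CB1OC(C)(C)C(C)(C)O1 | intermediate
11 | tetrabromothiophene | Brc1sc(Br)c(Br)c1Br | starting material
12 | (3,4,5-tribromothiophen-2-yl)lithium | [Li]c1sc(Br)c(Br)c1Br | intermediate
13 | 2,3,4-tribromothiophene | Brc1scc(Br)c1Br | intermediate
14 | 2,3,4-tribromothiophene 1-oxide (racemic at sulfur) | O=S1C=C(Br)C(Br)=C1Br | intermediate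
15 | 2,3,4-tribromothiophene 1,1-dioxide | O=S1(=O)C=C(Br)C(Br)=C1Br | intermediate
16 | 1,5,6-tribromo-2-(2,4-dibromo-6-methoxyphenoxy)-3-(4,4,5,5-tetramethyl-1,3,2-dioxaborolan-2-yl)-7-thiabicyclo[2.2.1]hepta-2,5-diene 7,7-dioxide (racemic) | O=S1(=O)C2(Br)C(Br)=C(Br)C1C(B3OC(C)(C)C(C)(C)O3)=C2Oc2c(OC)cc(Br)cc2Br | intermediate
17 | 2-[3,4,5-tribromo-2-(2,4-dibromo-6-methoxyphenoxy)phenyl]-4,4,5,5-tetramethyl-1,3,2-dioxaborolane | COc1cc(Br)cc(Br)c1Oc1c(B2OC(C)(C)C(C)(C)O2)cc(Br)c(Br)c1Br | intermediate
18 | 3,4,5-tribromo-2-(2,4-dibromo-6-methoxyphenoxy)phenol | COc1cc(Br)cc(Br)c1Oc1c(O)cc(Br)c(Br)c1Br | intermediate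
19 | 3,4,5-tribromo-2-(2,4-dibromo-6-hydroxyphenoxy)phenol | Oc1cc(Br)cc(Br)c1Oc1c(O)cc(Br)c(Br)c1Br | target

**Step count and risks**
Total step count: 10. Longest linear sequence: 8 steps (steps 1–5, 8, 9 and 10, from guaiacol); the thiophene branch (steps 6 and 7) joins at step 8.

Most likely to fail:

1. Step 8. The cycloaddition may proceed with the reverse orientation or as a mixture, or self-dimerisation of the diene and thermal decay of the ynol ether may outpace it. The fallback gives up the ring construction and makes the diaryl ether bond by nucleophilic aromatic substitution; it sets out from 1 and comes back to the route at 19. Guaiacol 1 would be tribrominated (Br2, 3 equiv, AcOH) to 2,3,4-tribromo-6-methoxyphenol F1. Its phenoxide (K2CO3, DMF, 90 °C) would displace fluoride from commercial 3,5-dibromo-2-fluorobenzaldehyde (O=Cc1cc(Br)cc(Br)c1F), activated by the ortho formyl group, to give 3,5-dibromo-2-(2,3,4-tribromo-6-methoxyphenoxy)benzaldehyde F2. Baeyer–Villiger oxidation (mCPBA, CH2Cl2) should give 3,5-dibromo-2-(2,3,4-tribromo-6-methoxyphenoxy)phenyl formate F3, and methanolysis (K2CO3, MeOH) 3,5-dibromo-2-(2,3,4-tribromo-6-methoxyphenoxy)phenol F4. Demethylation with BBr3 as in step 10 would then give 19.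

2. Step 7. S-oxidation of the strongly deactivated tribromothiophene may stall, or the sulfone may dimerise with loss of SO2 during oxidation and solvent exchange. The fallback introduces the α-bromine after the oxidation and releases the diene only in the presence of its partner; it sets out from 11 and comes back at 15. Zinc in aqueous AcOH would remove both α-bromines of 11 to give 3,4-dibromothiophene F5, a less deactivated thiophene. Trifluoroperacetic acid would oxidise it to the isolable 3,4-dibromothiophene 1,1-dioxide F6. Addition of Br2 across the diene (CH2Cl2) should give 2,3,4,5-tetrabromo-2,5-dihydrothiophene 1,1-dioxide F7, which can be stored. iPr2NEt in PhMe containing 10 would then eliminate HBr from F7 to generate 15, which is consumed in step 8 as it forms.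

3. Step 5. The C–B bond may be lost by protonolysis, or HCl may add across the electron-rich triple bond, when the boronate is released from the ate complex and isolated. The fallback replaces the carbanion and acid sequence by a catalytic dehydrogenative C–H borylation; it sets out from 6 and comes back at 10. Alkyne 6 would be treated with pinacolborane ([H]B1OC(C)(C)C(C)(C)O1), catalytic Fe(OTf)2 and catalytic DABCO in PhMe with gentle heating, hydrogen being the only by-product. The filtered toluene solution of 10 would pass directly into step 8; this detour creates no compound outside the list (entry F0).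

**Further compounds**
F1 | step 8 | 2,3,4-tribromo-6-methoxyphenol | COc1cc(Br)c(Br)c(Br)c1O
F2 | step 8 | 3,5-dibromo-2-(2,3,4-tribromo-6-methoxyphenoxy)benzaldehyde | COc1cc(Br)c(Br)c(Br)c1Oc1c(C=O)cc(Br)cc1Br
F3 | step 8 | 3,5-dibromo-2-(2,3,4-tribromo-6-methoxyphenoxy)phenyl formate | COc1cc(Br)c(Br)c(Br)c1Oc1c(OC=O)cc(Br)cc1Br
F4 | step 8 | 3,5-dibromo-2-(2,3,4-tribromo-6-methoxyphenoxy)phenol | COc1cc(Br)c(Br)c(Br)c1Oc1c(O)cc(Br)cc1Br
F5 | step 7 | 3,4-dibromothiophene | Brc1cscc1Br
F6 | step 7 | 3,4-dibromothiophene 1,1-dioxide | O=S1(=O)C=C(Br)C(Br)=C1
F7 | step 7 | 2,3,4,5-tetrabromo-2,5-dihydrothiophene 1,1-dioxide | O=S1(=O)C(Br)C(Br)=C(Br)C1Br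
F0 | step 5 | none | none
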